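**Retrosynthetic overview**

1. The target comes from global hydrogenolysis of the protected dimer 17, which is formed by Friedel–Crafts union of C4 of the upper unit with C8 of the lower unit. The C4 electrophile 16 is made from (−)-epigallocatechin 12 (upper rings A, B, C and the upper C2/C3 stereocentres) by phenol benzylation, galloylation with acid 14 and C4 oxidation. The nucleophile is the lower flavan-3-ol 11.
2. 11 comes from the racemic flavan-3-one 10, where a dynamic kinetic resolution sets C2 and C3 cis. 10 comes from the 2-aryl-3-hydroxy-3-(mesyloxymethyl)-2,3-dihydrobenzofuran 9 by ring expansion: the five-membered ring O1–C2–C3–C3a–C7a becomes the lower pyran ring when the exocyclic CH2 is inserted between C3 and the arene by a 1,2-aryl shift.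
3. Enabling feature: ring A of the lower unit is a phloroglucinol ring, so the migrating carbon (C4a of the flavan) has O1 and the C5 oxygen ortho and the C7 oxygen para and bridges readily. The C3 oxygen of the target is the carbinol that drives the shift, and the C4 methylene is the former exocyclic carbon.
4. 9 comes from Norrish–Yang photocyclisation of the threefold-symmetric aryl glyoxylate 6 (C2–C3 bond, furan ring). 6 is built from phloroglucinol triacetate 3 and three 3,4,5-tris(benzyloxy)benzyl units: one becomes ring B with C2, two serve as ring A protecting groups.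
5. Ring order: lower ring A (bought) → lower furan ring (light) → lower pyran ring (expansion) → interflavan bond. Upper rings A, B and C are bought with 12 and the galloyl ring with 14.

Key step: step 7

Assumption: the ruthenium catalyst of step 8 and the Rh2(PTTL)4 catalyst named in one fallback are each taken as whichever antipode gives the enantiomer drawn, and compounds 1, 3, 12 and 14 are taken as commercial.

**Step 1**
Reactants: 1 [3,4,5-tris(benzyloxy)phenyl]methanol
Product: 2 1,2,3-tris(benzyloxy)-5-(chloromethyl)benzene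
Conditions: SOCl2, CH2Cl2, 0 °C → rt
Reagents that add atoms: thionyl chloride, O=S(Cl)Cl
Why: Chlorodehydroxylation of an electron-rich benzylic alcohol through its chlorosulfite (alcohol-to-chloride substitution); no stereocentre is involved.

**Step 2**
Reactants: 2 1,2,3-tris(benzyloxy)-5-(chloromethyl)benzene (3.3 equiv); 3 benzene-1,3,5-triyl triacetate
Product: 4 1,3,5-tris{[3,4,5-tris(benzyloxy)benzyl]oxy}benzene
Conditions: NaH (6.5 equiv), DMF, 0 °C; H2O (3 equiv) added slowly; rt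
Reagents that add atoms: 1,2,3-tris(benzyloxy)-5-(chloromethyl)benzene (compound 2, its second and third equivalents), ClCc1cc(OCc2ccccc2)c(OCc2ccccc2)c(OCc2ccccc2)c1
Why: Threefold Williamson ether synthesis in which hydroxide made in the flask unmasks the phenoxides of the triacetate one after another, so that each is O-alkylated by one equivalent of the benzylic chloride before C-alkylation of the ambident phloroglucinol anion can compete.

**Step 3**
Reactants: 4 1,3,5-tris{[3,4,5-tris(benzyloxy)benzyl]oxy}benzene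
Product: 6 methyl 2-oxo-2-(2,4,6-tris{[3,4,5-tris(benzyloxy)benzyl]oxy}phenyl)acetate, via aroylformyl chloride 5 (not isolated)
Conditions: (COCl)2, CH2Cl2, 0 °C → rt; then MeOH, pyridine, 0 °C
Reagents that add atoms: oxalyl chloride, O=C(Cl)C(Cl)=O; methanol, CO
Why: Uncatalysed Friedel–Crafts acylation of the phloroglucinol-type core at one of its three equivalent CH positions (the pyrogallol-type outer rings are too weakly activated to react without a Lewis acid, and the first acyl group deactivates the core against a second), followed by methanolysis of the acid chloride to the α-keto ester.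

**Step 4**
Reactants: 6 methyl 2-oxo-2-(2,4,6-tris{[3,4,5-tris(benzyloxy)benzyl]oxy}phenyl)acetate
Product: 7 methyl 3-hydroxy-2-[3,4,5-tris(benzyloxy)phenyl]-4,6-bis{[3,4,5-tris(benzyloxy)benzyl]oxy}-2,3-dihydro-1-benzofuran-3-carboxylate (racemic, both C2/C3 diastereomers)
Conditions: hν (365 nm LED), degassed benzene, rt
Reagents that add atoms: none
Why: Norrish–Yang photocyclisation, in which the n,π* excited keto group abstracts a hydrogen atom from an ortho O–CH2Ar group (1,6-hydrogen transfer) and the 1,5-biradical recombines to the C2–C3 bond of the dihydrobenzofuran; the two ortho ethers are identical so only one constitution can form, and the uncontrolled configurations are harmless because C3 becomes trigonal in step 7 and C2 is reset in step 8.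

**Step 5**
Reactants: 7 methyl 3-hydroxy-2-[3,4,5-tris(benzyloxy)phenyl]-4,6-bis{[3,4,5-tris(benzyloxy)benzyl]oxy}-2,3-dihydro-1-benzofuran-3-carboxylate
Product: 8 3-(hydroxymethyl)-2-[3,4,5-tris(benzyloxy)phenyl]-4,6-bis{[3,4,5-tris(benzyloxy)benzyl]oxy}-2,3-dihydro-1-benzofuran-3-ol (racemic, both diastereomers)
Conditions: LiBH4, THF, 0 °C → rt
Reagents that add atoms: none
Why: Borohydride reduction of an α-hydroxy ester to the primary alcohol, accelerated by the neighbouring alkoxide; the ethers and the tertiary alcohol are inert and no stereocentre is touched.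

**Step 6**
Reactants: 8 3-(hydroxymethyl)-2-[3,4,5-tris(benzyloxy)phenyl]-4,6-bis{[3,4,5-tris(benzyloxy)benzyl]oxy}-2,3-dihydro-1-benzofuran-3-ol
Product: 9 {3-hydroxy-2-[3,4,5-tris(benzyloxy)phenyl]-4,6-bis{[3,4,5-tris(benzyloxy)benzyl]oxy}-2,3-dihydro-1-benzofuran-3-yl}methyl methanesulfonate (racemic, both diastereomers; used crude)
Conditions: MsCl (1.05 equiv), Et3N, CH2Cl2, −30 °C
Reagents that add atoms: methanesulfonyl chloride, CS(=O)(=O)Cl
Why: Selective O-sulfonylation of the primary hydroxyl; the tertiary benzylic hydroxyl is too hindered to react at low temperature.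

**Step 7**
Reactants: 9 {3-hydroxy-2-[3,4,5-tris(benzyloxy)phenyl]-4,6-bis{[3,4,5-tris(benzyloxy)benzyl]oxy}-2,3-dihydro-1-benzofuran-3-yl}methyl methanesulfonate
Product: 10 2-[3,4,5-tris(benzyloxy)phenyl]-5,7-bis{[3,4,5-tris(benzyloxy)benzyl]oxy}chroman-3-one (racemic)
Conditions: LiClO4, 2,6-lutidine, THF, 45 °C
Reagents that add atoms: none
Why: The primary mesylate ionises with anchimeric assistance from ring A carbon C3a, which is flanked by O1 and the C4 ether oxygen and is para to the C6 ether oxygen, so ipso attack gives a spirocyclopropyl arenium (phenonium) ion whose charge rests on three oxygens; the lone pair of the C3 hydroxyl then pushes, the C3–C3a bond breaks, ring A rearomatises and loss of the proton to 2,6-lutidine leaves the C3 ketone, with the former exocyclic CH2 inserted between C3 and the arene as C4 of the chroman. The closest known reaction type is the semipinacol (Tiffeneau–Demjanov-type) ring expansion of indan-1-ols carrying a leaving group on a 1-methyl substituent to 2-tetralones by aryl migration, and lithium perchlorate with a weak base in THF is the usual medium for semipinacol shifts of β-hydroxy sulfonates. The six-membered ring is not closed by a cyclisation but by this 1,2-carbon shift; the only closure on the way is the 3-exo ipso attack that forms the transient cyclopropane, which reopens at its other bond. No new stereocentre is formed: C3 becomes trigonal and C2 is carried over as the labile centre α to the ketone that step 8 exploits. The step needs migration of the aryl carbon in preference to C2 and to epoxide closure, and it needs the tertiary benzylic C3–O bond to stay intact; this is secured by the trioxygenated migrating carbon, the absence of hydrogen on C3 (no hydride shift), the electron-poor C2 (it carries O1) and the buffered, alkoxide-free medium.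

**Step 8**
Reactants: 10 2-[3,4,5-tris(benzyloxy)phenyl]-5,7-bis{[3,4,5-tris(benzyloxy)benzyl]oxy}chroman-3-one
Product: 11 (2R,3R)-2-[3,4,5-tris(benzyloxy)phenyl]-5,7-bis{[3,4,5-tris(benzyloxy)benzyl]oxy}chroman-3-ol (2,3-cis)
Conditions: RuCl(TsDPEN)(p-cymene) (2 mol%, the antipode that furnishes (2R,3R)-11), HCO2H/Et3N (1:1.5), DMF, 40 °C, Ar
Reagents that add atoms: none
Why: Asymmetric transfer hydrogenation with dynamic kinetic resolution: C2 (α to the ketone, benzylic, O-substituted) epimerises through the enol under Et3N faster than reduction, the chiral Ru–H fixes the 3R carbinol configuration (catalyst control), and hydride enters on the equatorial trajectory of the half-chair with the C2 aryl group pseudo-equatorial (substrate control), so the whole material should be funnelled to the (2R,3R) cis alcohol.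

**Step 9**
Reactants: 12 (−)-epigallocatechin
Product: 13 (2R,3R)-5,7-bis(benzyloxy)-2-[3,4,5-tris(benzyloxy)phenyl]chroman-3-ol
Conditions: BnBr (5.5 equiv), K2CO3, DMF, 0 °C → rt, Ar
Reagents that add atoms: benzyl bromide, BrCc1ccccc1
Why: Fivefold Williamson O-benzylation of the phenols with a carbonate base that leaves the much less acidic secondary C3 hydroxyl free; oxygen is excluded and the temperature kept low so that the pyran ring does not open through a ring B quinone methide and C2 is not epimerised.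

**Step 10**
Reactants: 13 (2R,3R)-5,7-bis(benzyloxy)-2-[3,4,5-tris(benzyloxy)phenyl]chroman-3-ol; 14 3,4,5-tris(benzyloxy)benzoic acid
Product: 15 (2R,3R)-5,7-bis(benzyloxy)-2-[3,4,5-tris(benzyloxy)phenyl]chroman-3-yl 3,4,5-tris(benzyloxy)benzoate
Conditions: DCC, DMAP, CH2Cl2, 0 °C → rt
Reagents that add atoms: none
Why: Steglich esterification, in which the O-acylisourea of acid 14 is passed on by DMAP as the acylpyridinium ion to the axial C3 hydroxyl; the C3–O bond of the alcohol is not touched, so C3 keeps its configuration.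

**Step 11**
Reactants: 15 (2R,3R)-5,7-bis(benzyloxy)-2-[3,4,5-tris(benzyloxy)phenyl]chroman-3-yl 3,4,5-tris(benzyloxy)benzoate
Product: 16 (2R,3R,4S)-5,7-bis(benzyloxy)-4-(2-ethoxyethoxy)-2-[3,4,5-tris(benzyloxy)phenyl]chroman-3-yl 3,4,5-tris(benzyloxy)benzoate (4β ether, 3,4-trans)
Conditions: DDQ, 2-ethoxyethanol, CH2Cl2, rt
Reagents that add atoms: 2-ethoxyethanol, CCOCCO
Why: Benzylic C4–H oxidation by DDQ (hydride abstraction assisted by the 5,7-dialkoxy ring A) and capture of the C4 cation by the alcohol on the face anti to the axial 3-acyloxy group, the usual C4 activation of benzylated flavan-3-ols; the new C4 configuration is lost again on ionisation in step 12.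

**Step 12**
Reactants: 11 (2R,3R)-2-[3,4,5-tris(benzyloxy)phenyl]-5,7-bis{[3,4,5-tris(benzyloxy)benzyl]oxy}chroman-3-ol (2 equiv, excess recovered); 16 (2R,3R,4S)-5,7-bis(benzyloxy)-4-(2-ethoxyethoxy)-2-[3,4,5-tris(benzyloxy)phenyl]chroman-3-yl 3,4,5-tris(benzyloxy)benzoate
Product: 17 octa-O-benzyl-epigallocatechin-3-O-gallate-(4β→8)-[3',4',5'-tri-O-benzyl-5,7-bis-O-(3,4,5-tris(benzyloxy)benzyl)epigallocatechin]; upper unit 2R,3R,4R, lower unit 2R,3R
Conditions: TMSOTf (0.3 equiv), CH2Cl2, −78 → −40 °C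
Reagents that add atoms: none
Why: Lewis-acid-mediated Friedel–Crafts coupling of the flavan-4-yl cation (the standard interflavan bond formation): the cation from 16 is captured by C8 of 11, the ring A position ortho to O1 and to the C7 oxygen and para to the C5 oxygen, on the β face anti to the axial 3-galloyloxy group (which can also shield the α face as a dioxolanylium ion), so C4 is set 4β (3,4-trans).

**Step 13**
Reactants: 17 protected dimer
Product: 18 epigallocatechin-3-O-gallate-(4β→8)-epigallocatechin (target)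
Conditions: H2 (1 atm), Pd(OH)2/C, THF/MeOH/H2O, rt
Reagents that add atoms: none
Why: Global hydrogenolysis of all benzyl-type C–O bonds (seventeen benzyl ethers and the two tris(benzyloxy)benzyl aryl ethers) under neutral conditions that leave the ester, the interflavan bond and all five stereocentres untouched.

**Compound list**

1 | [3,4,5-tris(benzyloxy)phenyl]methanol | OCc1cc(OCc2ccccc2)c(OCc2ccccc2)c(OCc2ccccc2)c1 | starting material

2 | 1,2,3-tris(benzyloxy)-5-(chloromethyl)benzene | ClCc1cc(OCc2ccccc2)c(OCc2ccccc2)c(OCc2ccccc2)c1 | intermediate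

3 | benzene-1,3,5-triyl triacetate | CC(=O)Oc1cc(OC(C)=O)cc(OC(C)=O)c1 | starting material

4 | 1,3,5-tris{[3,4,5-tris(benzyloxy)benzyl]oxy}benzene | c1(OCc2cc(OCc3ccccc3)c(OCc3ccccc3)c(OCc3ccccc3)c2)cc(OCc2cc(OCc3ccccc3)c(OCc3ccccc3)c(OCc3ccccc3)c2)cc(OCc2cc(OCc3ccccc3)c(OCc3ccccc3)c(OCc3ccccc3)c2)c1 | intermediate

5 | 2-oxo-2-(2,4,6-tris{[3,4,5-tris(benzyloxy)benzyl]oxy}phenyl)acetyl chloride (not isolated) | O=C(Cl)C(=O)c1c(OCc2cc(OCc3ccccc3)c(OCc3ccccc3)c(OCc3ccccc3)c2)cc(OCc2cc(OCc3ccccc3)c(OCc3ccccc3)c(OCc3ccccc3)c2)cc1OCc1cc(OCc2ccccc2)c(OCc2ccccc2)c(OCc2ccccc2)c1 | intermediate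

6 | methyl 2-oxo-2-(2,4,6-tris{[3,4,5-tris(benzyloxy)benzyl]oxy}phenyl)acetate | COC(=O)C(=O)c1c(OCc2cc(OCc3ccccc3)c(OCc3ccccc3)c(OCc3ccccc3)c2)cc(OCc2cc(OCc3ccccc3)c(OCc3ccccc3)c(OCc3ccccc3)c2)cc1OCc1cc(OCc2ccccc2)c(OCc2ccccc2)c(OCc2ccccc2)c1 | intermediate

7 | methyl 3-hydroxy-2-[3,4,5-tris(benzyloxy)phenyl]-4,6-bis{[3,4,5-tris(benzyloxy)benzyl]oxy}-2,3-dihydro-1-benzofuran-3-carboxylate (racemic, both C2/C3 diastereomers, hence no stereo descriptors) | COC(=O)C1(O)C(c2cc(OCc3ccccc3)c(OCc3ccccc3)c(OCc3ccccc3)c2)Oc2cc(OCc3cc(OCc4ccccc4)c(OCc4ccccc4)c(OCc4ccccc4)c3)cc(OCc3cc(OCc4ccccc4)c(OCc4ccccc4)c(OCc4ccccc4)c3)c21 | intermediate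

8 | 3-(hydroxymethyl)-2-[3,4,5-tris(benzyloxy)phenyl]-4,6-bis{[3,4,5-tris(benzyloxy)benzyl]oxy}-2,3-dihydro-1-benzofuran-3-ol (racemic, both diastereomers) | OCC1(O)C(c2cc(OCc3ccccc3)c(OCc3ccccc3)c(OCc3ccccc3)c2)Oc2cc(OCc3cc(OCc4ccccc4)c(OCc4ccccc4)c(OCc4ccccc4)c3)cc(OCc3cc(OCc4ccccc4)c(OCc4ccccc4)c(OCc4ccccc4)c3)c21 | intermediate

9 | {3-hydroxy-2-[3,4,5-tris(benzyloxy)phenyl]-4,6-bis{[3,4,5-tris(benzyloxy)benzyl]oxy}-2,3-dihydro-1-benzofuran-3-yl}methyl methanesulfonate (racemic, both diastereomers) | CS(=O)(=O)OCC1(O)C(c2cc(OCc3ccccc3)c(OCc3ccccc3)c(OCc3ccccc3)c2)Oc2cc(OCc3cc(OCc4ccccc4)c(OCc4ccccc4)c(OCc4ccccc4)c3)cc(OCc3cc(OCc4ccccc4)c(OCc4ccccc4)c(OCc4ccccc4)c3)c21 | intermediate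

10 | 2-[3,4,5-tris(benzyloxy)phenyl]-5,7-bis{[3,4,5-tris(benzyloxy)benzyl]oxy}chroman-3-one (racemic at C2) | O=C1Cc2c(OCc3cc(OCc4ccccc4)c(OCc4ccccc4)c(OCc4ccccc4)c3)cc(OCc3cc(OCc4ccccc4)c(OCc4ccccc4)c(OCc4ccccc4)c3)cc2OC1c1cc(OCc2ccccc2)c(OCc2ccccc2)c(OCc2ccccc2)c1 | intermediate

11 | (2R,3R)-2-[3,4,5-tris(benzyloxy)phenyl]-5,7-bis{[3,4,5-tris(benzyloxy)benzyl]oxy}chroman-3-ol | O[C@@H]1Cc2c(OCc3cc(OCc4ccccc4)c(OCc4ccccc4)c(OCc4ccccc4)c3)cc(OCc3cc(OCc4ccccc4)c(OCc4ccccc4)c(OCc4ccccc4)c3)cc2O[C@@H]1c1cc(OCc2ccccc2)c(OCc2ccccc2)c(OCc2ccccc2)c1 | intermediate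

12 | (−)-epigallocatechin, (2R,3R) | O[C@@H]1Cc2c(O)cc(O)cc2O[C@@H]1c1cc(O)c(O)c(O)c1 | starting material

13 | (2R,3R)-5,7-bis(benzyloxy)-2-[3,4,5-tris(benzyloxy)phenyl]chroman-3-ol | O[C@@H]1Cc2c(OCc3ccccc3)cc(OCc3ccccc3)cc2O[C@@H]1c1cc(OCc2ccccc2)c(OCc2ccccc2)c(OCc2ccccc2)c1 | intermediate

14 | 3,4,5-tris(benzyloxy)benzoic acid | OC(=O)c1cc(OCc2ccccc2)c(OCc2ccccc2)c(OCc2ccccc2)c1 | starting material

15 | (2R,3R)-5,7-bis(benzyloxy)-2-[3,4,5-tris(benzyloxy)phenyl]chroman-3-yl 3,4,5-tris(benzyloxy)benzoate | O=C(O[C@@H]1Cc2c(OCc3ccccc3)cc(OCc3ccccc3)cc2O[C@@H]1c1cc(OCc2ccccc2)c(OCc2ccccc2)c(OCc2ccccc2)c1)c1cc(OCc2ccccc2)c(OCc2ccccc2)c(OCc2ccccc2)c1 | intermediate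

16 | (2R,3R,4S)-5,7-bis(benzyloxy)-4-(2-ethoxyethoxy)-2-[3,4,5-tris(benzyloxy)phenyl]chroman-3-yl 3,4,5-tris(benzyloxy)benzoate | O=C(O[C@@H]1[C@@H](OCCOCC)c2c(OCc3ccccc3)cc(OCc3ccccc3)cc2O[C@@H]1c1cc(OCc2ccccc2)c(OCc2ccccc2)c(OCc2ccccc2)c1)c1cc(OCc2ccccc2)c(OCc2ccccc2)c(OCc2ccccc2)c1 | intermediate

17 | octa-O-benzyl-epigallocatechin-3-O-gallate-(4β→8)-[3',4',5'-tri-O-benzyl-5,7-bis-O-(3,4,5-tris(benzyloxy)benzyl)epigallocatechin] | O=C(O[C@@H]1[C@@H](c2c(OCc3cc(OCc4ccccc4)c(OCc4ccccc4)c(OCc4ccccc4)c3)cc(OCc3cc(OCc4ccccc4)c(OCc4ccccc4)c(OCc4ccccc4)c3)c3c2O[C@H](c2cc(OCc4ccccc4)c(OCc4ccccc4)c(OCc4ccccc4)c2)[C@H](O)C3)c2c(OCc3ccccc3)cc(OCc3ccccc3)cc2O[C@@H]1c1cc(OCc2ccccc2)c(OCc2ccccc2)c(OCc2ccccc2)c1)c1cc(OCc2ccccc2)c(OCc2ccccc2)c(OCc2ccccc2)c1 | intermediate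

18 | epigallocatechin-3-O-gallate-(4β→8)-epigallocatechin | O=C(O[C@@H]1[C@@H](c2c(O)cc(O)c3c2O[C@H](c2cc(O)c(O)c(O)c2)[C@H](O)C3)c2c(O)cc(O)cc2O[C@@H]1c1cc(O)c(O)c(O)c1)c1cc(O)c(O)c(O)c1 | target

**Step count and risks**

Total step count: 13. Longest linear sequence: 10 (steps 1–8, 12, 13).

Steps most likely to fail:

Step 7. The C3 hydroxyl may close onto the primary sulfonate (spiro-epoxide, then opening at the benzylic carbon), or the tertiary benzylic C3–O bond may ionise with aromatisation to the benzofuran. The fallback replaces sulfonate ionisation by diazoalkane homologation of a ketone and is still a one-carbon expansion of the furan ring. It sets out from 8: glycol cleavage (NaIO4, THF/H2O, rt) should give the ketone 2-[3,4,5-tris(benzyloxy)phenyl]-4,6-bis{[3,4,5-tris(benzyloxy)benzyl]oxy}-1-benzofuran-3(2H)-one F1. Treatment with TMSCHN2 and BF3·OEt2 (CH2Cl2, −78 °C), in which the electron-rich aryl carbon should migrate in preference to C2, should give the α-silyl ketone 2-[3,4,5-tris(benzyloxy)phenyl]-5,7-bis{[3,4,5-tris(benzyloxy)benzyl]oxy}-4-(trimethylsilyl)chroman-3-one F2. Protodesilylation on acidic work-up (aq. HCl, THF, 0 °C) comes back to the route at 10.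

Step 4. The excited keto ester may be quenched by electron transfer from the many benzyloxy-substituted rings, or hydrogen abstraction may end in fragmentation instead of ring closure. The fallback replaces the photochemical step by a thermal carbenoid C–H insertion. It sets out from 6: condensation with TsNHNH2 (MeOH/THF, 50 °C) should give the tosylhydrazone methyl 2-(2-tosylhydrazinylidene)-2-(2,4,6-tris{[3,4,5-tris(benzyloxy)benzyl]oxy}phenyl)acetate F3. Base-induced loss of sulfinate (DBU, CH2Cl2, rt; Bamford–Stevens-type) should give the diazo ester methyl 2-diazo-2-(2,4,6-tris{[3,4,5-tris(benzyloxy)benzyl]oxy}phenyl)acetate F4. Rh2(PTTL)4-catalysed 1,5 C–H insertion into an ortho O–CH2Ar group (catalyst of the handedness that delivers 2S,3R; toluene, −60 °C) should give the cis ester methyl (2S,3R)-2-[3,4,5-tris(benzyloxy)phenyl]-4,6-bis{[3,4,5-tris(benzyloxy)benzyl]oxy}-2,3-dihydro-1-benzofuran-3-carboxylate F5. Hydroxylation of its ester enolate (KHMDS, THF, −78 °C; 2-(phenylsulfonyl)-3-phenyloxaziridine) comes back to the route at 7; the configuration at C2 is of no consequence there because step 8 resets it.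

Step 8. The epimerisation at C2 may be too slow relative to hydride transfer, or the catalyst may discriminate the carbonyl faces poorly, so that enantiomeric purity or the cis/trans outcome suffers. The fallback replaces catalyst control by substrate-controlled reduction and classical resolution. It sets out from 10: reduction with LiB(s-Bu)3H (THF, −78 °C) should give, by equatorial hydride attack, the racemic cis alcohol rac-(2R*,3R*)-2-[3,4,5-tris(benzyloxy)phenyl]-5,7-bis{[3,4,5-tris(benzyloxy)benzyl]oxy}chroman-3-ol F6. Esterification with (S)-2-methoxy-2-phenylacetic acid (EDC·HCl, DMAP, CH2Cl2, 0 °C) and chromatographic separation of the two diastereomers should give the ester (2R,3R)-2-[3,4,5-tris(benzyloxy)phenyl]-5,7-bis{[3,4,5-tris(benzyloxy)benzyl]oxy}chroman-3-yl (S)-2-methoxy-2-phenylacetate F7. Saponification (LiOH, THF/MeOH/H2O) comes back to the route at 11.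

**Further compounds**

F1 | step 7 | 2-[3,4,5-tris(benzyloxy)phenyl]-4,6-bis{[3,4,5-tris(benzyloxy)benzyl]oxy}-1-benzofuran-3(2H)-one (racemic) | O=C1C(c2cc(OCc3ccccc3)c(OCc3ccccc3)c(OCc3ccccc3)c2)Oc2cc(OCc3cc(OCc4ccccc4)c(OCc4ccccc4)c(OCc4ccccc4)c3)cc(OCc3cc(OCc4ccccc4)c(OCc4ccccc4)c(OCc4ccccc4)c3)c21

F2 | step 7 | 2-[3,4,5-tris(benzyloxy)phenyl]-5,7-bis{[3,4,5-tris(benzyloxy)benzyl]oxy}-4-(trimethylsilyl)chroman-3-one (racemic, both diastereomers) | O=C1C([Si](C)(C)C)c2c(OCc3cc(OCc4ccccc4)c(OCc4ccccc4)c(OCc4ccccc4)c3)cc(OCc3cc(OCc4ccccc4)c(OCc4ccccc4)c(OCc4ccccc4)c3)cc2OC1c1cc(OCc2ccccc2)c(OCc2ccccc2)c(OCc2ccccc2)c1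

F3 | step 4 | methyl 2-(2-tosylhydrazinylidene)-2-(2,4,6-tris{[3,4,5-tris(benzyloxy)benzyl]oxy}phenyl)acetate | COC(=O)C(=NNS(=O)(=O)c1ccc(C)cc1)c1c(OCc2cc(OCc3ccccc3)c(OCc3ccccc3)c(OCc3ccccc3)c2)cc(OCc2cc(OCc3ccccc3)c(OCc3ccccc3)c(OCc3ccccc3)c2)cc1OCc1cc(OCc2ccccc2)c(OCc2ccccc2)c(OCc2ccccc2)c1

F4 | step 4 | methyl 2-diazo-2-(2,4,6-tris{[3,4,5-tris(benzyloxy)benzyl]oxy}phenyl)acetate | COC(=O)C(=[N+]=[N-])c1c(OCc2cc(OCc3ccccc3)c(OCc3ccccc3)c(OCc3ccccc3)c2)cc(OCc2cc(OCc3ccccc3)c(OCc3ccccc3)c(OCc3ccccc3)c2)cc1OCc1cc(OCc2ccccc2)c(OCc2ccccc2)c(OCc2ccccc2)c1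

F5 | step 4 | methyl (2S,3R)-2-[3,4,5-tris(benzyloxy)phenyl]-4,6-bis{[3,4,5-tris(benzyloxy)benzyl]oxy}-2,3-dihydro-1-benzofuran-3-carboxylate (2,3-cis) | c1(OCc2cc(OCc3ccccc3)c(OCc3ccccc3)c(OCc3ccccc3)c2)cc(OCc2cc(OCc3ccccc3)c(OCc3ccccc3)c(OCc3ccccc3)c2)c2c(c1)O[C@H](c1cc(OCc3ccccc3)c(OCc3ccccc3)c(OCc3ccccc3)c1)[C@@H]2C(=O)OC

F6 | step 8 | rac-(2R*,3R*)-2-[3,4,5-tris(benzyloxy)phenyl]-5,7-bis{[3,4,5-tris(benzyloxy)benzyl]oxy}chroman-3-ol (racemate, one enantiomer drawn) | O[C@@H]1Cc2c(OCc3cc(OCc4ccccc4)c(OCc4ccccc4)c(OCc4ccccc4)c3)cc(OCc3cc(OCc4ccccc4)c(OCc4ccccc4)c(OCc4ccccc4)c3)cc2O[C@@H]1c1cc(OCc2ccccc2)c(OCc2ccccc2)c(OCc2ccccc2)c1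

F7 | step 8 | (2R,3R)-2-[3,4,5-tris(benzyloxy)phenyl]-5,7-bis{[3,4,5-tris(benzyloxy)benzyl]oxy}chroman-3-yl (S)-2-methoxy-2-phenylacetate | CO[C@H](C(=O)O[C@@H]1Cc2c(OCc3cc(OCc4ccccc4)c(OCc4ccccc4)c(OCc4ccccc4)c3)cc(OCc3cc(OCc4ccccc4)c(OCc4ccccc4)c(OCc4ccccc4)c3)cc2O[C@@H]1c1cc(OCc2ccccc2)c(OCc2ccccc2)c(OCc2ccccc2)c1)c1ccccc1
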